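The 2,3-dimethylchroman-4-one ring is disconnected at its O1–C2 bond. The precursor is an ortho-tigloyl phenol in which the second ortho oxygen and the hexanoic acid are tied together as a dihydrocoumarin lactone, so only the future O1 is free. A quinidine-catalysed 6-endo-trig oxa-Michael addition of this phenol to the enone β-carbon closes the pyranone ring and sets C2; C3, next to the C4 ketone, is then equilibrated to trans in the same flask. The step exploits the β-aryloxy ketone O1–C2–C3–C4(=O) of the pyranone ring. The benzylic centre is set first by iminium-catalysed Friedel–Crafts alkylation; the prenyl group arrives by Stille coupling, and lactone hydrolysis ends the route.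

Key step: step 4

Remark: tricyclic intermediates are numbered as pyrano[2,3-f]chromenes (lactone O1, C2, C3, C4; pyranone O7, C8, C9, C10), so C8 and C9 become C2 and C3 of the target chromanone; acylation of lactone 5 is assumed to occur at C8, para to the C5 methoxy group.

Step 1
Reactants: 1 3,5-dimethoxyphenol; 2 (E)-hex-2-enal
Product: 4 (4R)-5,7-dimethoxy-4-propylchroman-2-ol (lactol; both C2 epimers), via hydroxy aldehyde 3 (not isolated)
Conditions: (S)-2-[diphenyl(trimethylsilyloxy)methyl]pyrrolidine (20 mol %), PhCO2H (20 mol %), toluene, 0 °C → rt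
Reagents that add atoms: none
Why: Iminium-catalysed Friedel–Crafts alkylation of an electron-rich phenol followed by hemiacetalisation: the CPh2(OTMS) group of the (S)-catalyst shields one face of the E-iminium of 2, so the carbon of 1 ortho to OH and para to OMe adds to the open face of the β-carbon and should set C4 as R, and closure of 3 to the lactol drives the sequence.

Step 2
Reactants: 4 (4R)-5,7-dimethoxy-4-propylchroman-2-ol
Product: 5 (4R)-5,7-dimethoxy-4-propylchroman-2-one
Conditions: (n-Pr4N)RuO4 (5 mol %), N-methylmorpholine N-oxide, 4 Å MS, CH2Cl2, rt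
Reagents that add atoms: none
Why: Ley–Griffith oxidation of a lactol to the lactone; C4 is β to the new carbonyl and cannot epimerise, and the lactone now masks both the acid and one phenol oxygen.

Step 3
Reactants: 5 (4R)-5,7-dimethoxy-4-propylchroman-2-one; 6 tigloyl chloride [(E)-2-methylbut-2-enoyl chloride]
Product: 8 (4R)-7-hydroxy-5-methoxy-8-[(E)-2-methylbut-2-enoyl]-4-propylchroman-2-one, via methoxy ketone 7 (not isolated)
Conditions: AlCl3 (3 equiv), CH2Cl2, −20 °C → rt; cold dilute HCl quench
Reagents that add atoms: none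
Why: Friedel–Crafts acylation at C8 (para to the C5 methoxy group and less hindered than C6) followed by chelation-controlled AlCl3 cleavage of the only methyl ether ortho to the new ketone (C7) should free the nucleophilic oxygen and leave the C5 methoxy group intact; low temperature and a prompt quench are meant to keep the enone open.

Step 4
Reactants: 8 (4R)-7-hydroxy-5-methoxy-8-[(E)-2-methylbut-2-enoyl]-4-propylchroman-2-one
Product: 10 (4R,8S,9S)-5-methoxy-8,9-dimethyl-4-propyl-3,4,8,9-tetrahydro-2H,10H-pyrano[2,3-f]chromene-2,10-dione (trans-chromanone), via cis-chromanone 9 (not isolated)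
Conditions: quinidine (20 mol %), PhCl, 15 °C; then MgBr2·OEt2 (1 equiv), Et3N (2 equiv), CH2Cl2, rt
Reagents that add atoms: none
Why: The quinuclidine nitrogen of quinidine deprotonates the chelated C7 phenol while its C9 hydroxyl hydrogen-bonds the enone carbonyl, and the phenoxide oxygen adds to the β-carbon of the s-cis (E)-tigloyl group to form the O7–C8 bond, the resulting enol being protonated at the α-carbon. The closest known reaction type is the cinchona-alkaloid-catalysed intramolecular oxa-Michael addition of ortho-tigloylphenols to 2,3-dimethylchroman-4-ones. The pyranone ring closes in the 6-endo-trig mode. The oxygen-bearing centre C8 (S, the future C2) is set by the catalyst, quinidine being chosen as the pseudoenantiomer of quinine, which is expected to give the R series; C9 is first set by kinetic protonation (mainly cis, 9) and then brought to S (trans, both methyls pseudo-equatorial) by MgBr2/Et3N soft enolisation, which equilibrates only the carbon α to the ketone. The step needs site selectivity between the two phenolic oxygens ortho to the acyl group and face selectivity independent of the remote C4 centre: the first is secured because the other oxygen is locked in the lactone, the second by the catalyst, and the absence of strong base should suppress retro-Michael loss of C8.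

Step 5
Reactants: 10 (4R,8S,9S)-5-methoxy-8,9-dimethyl-4-propyl-3,4,8,9-tetrahydro-2H,10H-pyrano[2,3-f]chromene-2,10-dione
Product: 11 (4R,8S,9S)-6-iodo-5-methoxy-8,9-dimethyl-4-propyl-3,4,8,9-tetrahydro-2H,10H-pyrano[2,3-f]chromene-2,10-dione
Conditions: NIS (1.1 equiv), TFA (10 mol %), MeCN, 0 °C → rt
Reagents that add atoms: N-iodosuccinimide, O=C1CCC(=O)N1I
Why: Electrophilic aromatic iodination at C6, the only free ring position, which is flanked by the C5 methoxy group and ring oxygen O7 and is meta to the ketone-bearing carbon.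

Step 6
Reactants: 11 (4R,8S,9S)-6-iodo-5-methoxy-8,9-dimethyl-4-propyl-3,4,8,9-tetrahydro-2H,10H-pyrano[2,3-f]chromene-2,10-dione; 12 tributyl(3-methylbut-2-en-1-yl)stannane
Product: 13 (4R,8S,9S)-5-methoxy-8,9-dimethyl-6-(3-methylbut-2-en-1-yl)-4-propyl-3,4,8,9-tetrahydro-2H,10H-pyrano[2,3-f]chromene-2,10-dione
Conditions: Pd(PPh3)4 (10 mol %), DMF, 90 °C
Reagents that add atoms: none
Why: Stille coupling, in which reductive elimination through the unsubstituted allyl terminus should give the linear prenyl arene; the neutral conditions leave the lactone, the ketone and all three stereocentres untouched.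

Step 7
Reactants: 13 (4R,8S,9S)-5-methoxy-8,9-dimethyl-6-(3-methylbut-2-en-1-yl)-4-propyl-3,4,8,9-tetrahydro-2H,10H-pyrano[2,3-f]chromene-2,10-dione
Product: 14 (3R)-3-[(2S,3S)-5-hydroxy-7-methoxy-2,3-dimethyl-8-(3-methylbut-2-en-1-yl)-4-oxochroman-6-yl]hexanoic acid (target)
Conditions: LiOH (3 equiv), THF/H2O 3:1, 0 °C; then 1 M HCl to pH 3–4 at 0 °C
Reagents that add atoms: lithium hydroxide, [Li+].[OH-]
Why: Saponification of the aryl ester lactone should be fast at 0 °C; the phenoxide released is conjugated to the C4 ketone and lowers its α-acidity, which protects C2 and C3 from retro-Michael opening, and after cold acidification the C5 hydroxyl is held by a hydrogen bond to that ketone, so the open acid should be isolable.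

Compound list
1 | 3,5-dimethoxyphenol | COc1cc(O)cc(OC)c1 | starting material
2 | (E)-hex-2-enal | CCC/C=C/C=O | starting material
3 | (3R)-3-(2-hydroxy-4,6-dimethoxyphenyl)hexanal | CCC[C@H](CC=O)c1c(O)cc(OC)cc1OC | intermediate (not isolated)
4 | (4R)-5,7-dimethoxy-4-propylchroman-2-ol, lactol, both C2 epimers | CCC[C@@H]1CC(O)Oc2cc(OC)cc(OC)c21 | intermediate
5 | (4R)-5,7-dimethoxy-4-propylchroman-2-one | CCC[C@@H]1CC(=O)Oc2cc(OC)cc(OC)c21 | intermediate
6 | tigloyl chloride, (E)-2-methylbut-2-enoyl chloride | C/C=C(\C)C(=O)Cl | starting material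
7 | (4R)-5,7-dimethoxy-8-[(E)-2-methylbut-2-enoyl]-4-propylchroman-2-one | CCC[C@@H]1CC(=O)Oc2c(C(=O)/C(C)=C/C)c(OC)cc(OC)c21 | intermediate (not isolated)
8 | (4R)-7-hydroxy-5-methoxy-8-[(E)-2-methylbut-2-enoyl]-4-propylchroman-2-one | CCC[C@@H]1CC(=O)Oc2c(C(=O)/C(C)=C/C)c(O)cc(OC)c21 | intermediate
9 | (4R,8S,9R)-5-methoxy-8,9-dimethyl-4-propyl-3,4,8,9-tetrahydro-2H,10H-pyrano[2,3-f]chromene-2,10-dione, cis-chromanone | CCC[C@@H]1CC(=O)Oc2c3c(cc(OC)c21)O[C@@H](C)[C@@H](C)C3=O | intermediate (not isolated)
10 | (4R,8S,9S)-5-methoxy-8,9-dimethyl-4-propyl-3,4,8,9-tetrahydro-2H,10H-pyrano[2,3-f]chromene-2,10-dione, trans-chromanone | CCC[C@@H]1CC(=O)Oc2c3c(cc(OC)c21)O[C@@H](C)[C@H](C)C3=O | intermediate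
11 | (4R,8S,9S)-6-iodo-5-methoxy-8,9-dimethyl-4-propyl-3,4,8,9-tetrahydro-2H,10H-pyrano[2,3-f]chromene-2,10-dione | CCC[C@@H]1CC(=O)Oc2c3c(c(I)c(OC)c21)O[C@@H](C)[C@H](C)C3=O | intermediate
12 | tributyl(3-methylbut-2-en-1-yl)stannane | CCCC[Sn](CCCC)(CCCC)CC=C(C)C | starting material
13 | (4R,8S,9S)-5-methoxy-8,9-dimethyl-6-(3-methylbut-2-en-1-yl)-4-propyl-3,4,8,9-tetrahydro-2H,10H-pyrano[2,3-f]chromene-2,10-dione | CCC[C@@H]1CC(=O)Oc2c3c(c(CC=C(C)C)c(OC)c21)O[C@@H](C)[C@H](C)C3=O | intermediate
14 | (3R)-3-[(2S,3S)-5-hydroxy-7-methoxy-2,3-dimethyl-8-(3-methylbut-2-en-1-yl)-4-oxochroman-6-yl]hexanoic acid | CCC[C@H](CC(=O)O)c1c(O)c2c(c(CC=C(C)C)c1OC)O[C@@H](C)[C@H](C)C2=O | target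

Total step count: 7. Longest linear sequence: 7 steps (from 1 to 14).

Steps most likely to fail

Step 4 (key step). What may go wrong: weak face selection by quinidine on the hindered, chelated enone, or erosion of the new oxygen-bearing centre through retro-Michael opening during the equilibration. Fallback: a stereospecific Mitsunobu closure of the same O–C bond. It sets out from lactone 5. EtCOCl/AlCl3 (CH2Cl2, 0 °C → rt) should give, with loss of the ortho methyl group, (4R)-7-hydroxy-5-methoxy-8-propanoyl-4-propylchroman-2-one F1. Enolisation with Bu2BOTf (2.2 equiv)/i-Pr2NEt to the Z-enol borinate and addition of acetaldehyde (−78 °C, oxidative work-up) should give the two syn aldols, which are diastereomers because of C4 and are separated by chromatography: the wanted (4R)-7-hydroxy-8-[(2S,3R)-3-hydroxy-2-methylbutanoyl]-5-methoxy-4-propylchroman-2-one F2 and the unwanted (4R)-7-hydroxy-8-[(2R,3S)-3-hydroxy-2-methylbutanoyl]-5-methoxy-4-propylchroman-2-one F3. PPh3/DIAD (THF, 0 °C) then closes the ring from F2 by SN2 inversion at the carbinol carbon and comes back to the route at trans-chromanone 10.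

Step 3. What may go wrong: Lewis-acid-promoted closure of the freed phenol onto the enone before the chiral catalyst is present, addition of HCl to the enone, or acylation at C6. Fallback: build the enone under neutral conditions and unmask the phenol separately. It sets out from lactone 5. Rieche formylation (Cl2CHOMe, TiCl4, CH2Cl2, −20 °C) should give (4R)-5,7-dimethoxy-2-oxo-4-propylchromane-8-carbaldehyde F4, on which the site of substitution can be checked by NOE. Nozaki–Hiyama–Kishi addition of (E)-2-bromobut-2-ene (CrCl2, NiCl2 cat., DMF, rt), which tolerates the lactone and keeps the alkene geometry, should give (4R)-8-[(E)-1-hydroxy-2-methylbut-2-enyl]-5,7-dimethoxy-4-propylchroman-2-one F5 as a mixture of carbinol epimers. Dess–Martin oxidation gives methoxy ketone 7, now isolated, and BCl3 (CH2Cl2, −78 °C) cleaves the chelated C7 methyl ether to come back to the route at 8.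

Step 6. What may go wrong: slow oxidative addition at the doubly ortho-substituted iodide, protodeiodination, or transfer of the prenyl group through its tertiary terminus. Fallback: allylation followed by olefin cross-metathesis. It sets out from iodide 11. Stille coupling with allyltributylstannane (Pd(PPh3)4, DMF, 80 °C), which has no regiochemical ambiguity, should give (4R,8S,9S)-6-allyl-5-methoxy-8,9-dimethyl-4-propyl-3,4,8,9-tetrahydro-2H,10H-pyrano[2,3-f]chromene-2,10-dione F6. Cross-metathesis with 2-methylbut-2-ene (second-generation Grubbs catalyst, CH2Cl2, 40 °C) converts the allyl into the prenyl group and comes back to the route at 13.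

Further compounds
F1 | step 4 | (4R)-7-hydroxy-5-methoxy-8-propanoyl-4-propylchroman-2-one | CCC[C@@H]1CC(=O)Oc2c(C(=O)CC)c(O)cc(OC)c21
F2 | step 4 | (4R)-7-hydroxy-8-[(2S,3R)-3-hydroxy-2-methylbutanoyl]-5-methoxy-4-propylchroman-2-one | CCC[C@@H]1CC(=O)Oc2c(C(=O)[C@@H](C)[C@@H](C)O)c(O)cc(OC)c21
F3 | step 4 | (4R)-7-hydroxy-8-[(2R,3S)-3-hydroxy-2-methylbutanoyl]-5-methoxy-4-propylchroman-2-one | CCC[C@@H]1CC(=O)Oc2c(C(=O)[C@H](C)[C@H](C)O)c(O)cc(OC)c21
F4 | step 3 | (4R)-5,7-dimethoxy-2-oxo-4-propylchromane-8-carbaldehyde | CCC[C@@H]1CC(=O)Oc2c(C=O)c(OC)cc(OC)c21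
F5 | step 3 | (4R)-8-[(E)-1-hydroxy-2-methylbut-2-enyl]-5,7-dimethoxy-4-propylchroman-2-one | CCC[C@@H]1CC(=O)Oc2c(C(O)/C(C)=C/C)c(OC)cc(OC)c21
F6 | step 6 | (4R,8S,9S)-6-allyl-5-methoxy-8,9-dimethyl-4-propyl-3,4,8,9-tetrahydro-2H,10H-pyrano[2,3-f]chromene-2,10-dione | CCC[C@@H]1CC(=O)Oc2c3c(c(CC=C)c(OC)c21)O[C@@H](C)[C@H](C)C3=O
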